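The route rests on cutting two bonds of ring A at once: the diaryl ether bond from carbon 3 of ring A to the ring B oxygen and the bond from carbon 4 to its acetyl group. Carbons 3, 4 and 5 of ring A carry ether oxygen, acetyl and hydroxyl in a row, the pattern left when a phenoxide adds to an aryne and the new aryl anion takes the acyl group of a neighbouring ester. One operation should therefore join both halves and set ether, ketone and chelated phenol. The precursors are silylaryl triflate 13, with the acetate on carbon 5, and ring B phenol 20, its other hydroxyls benzylated.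

Key step: step 14

Remark: ring A is numbered from the methoxy-bearing carbon as carbon 1, then the CH as carbon 2, the ether carbon 3, the acetyl carbon 4, the hydroxyl carbon 5 and the methyl carbon 6. Ring B is numbered from the ether carbon as carbon 1, then the hydroxyl carbon 2, the methyl carbon 3, the methoxy carbon 4, the acetyl carbon 5 and the hydroxyl carbon 6. No compound in the route has a stereocentre.

Step 1
Reactants: 1 3-methoxy-2-methylphenol
Product: 2 3-methoxy-2-methylphenyl N,N-diethylcarbamate
Conditions: Et2NCOCl, K2CO3, MeCN, 80 °C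
Reagents that add atoms: N,N-diethylcarbamoyl chloride, CCN(CC)C(Cl)=O
Why: O-carbamoylation of the phenoxide (acyl substitution) masks the oxygen on carbon 5 of ring A for the C–H borylation and installs the strongest oxygen-based directing group for the later directed ortho metalation.

Step 2
Reactants: 2 3-methoxy-2-methylphenyl N,N-diethylcarbamate
Product: 4 5-hydroxy-3-methoxy-2-methylphenyl N,N-diethylcarbamate, via aryl pinacol boronate 3 (not isolated)
Conditions: [Ir(OMe)(cod)]2 (cat.), 4,4′-di-tert-butyl-2,2′-bipyridine, B2pin2, THF, 80 °C; then 30% H2O2, aq NaOH, 0 °C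
Reagents that add atoms: bis(pinacolato)diboron, CC1(C)OB(OC1(C)C)B1OC(C)(C)C(C)(C)O1 (boron in intermediate 3 only); hydrogen peroxide, OO
Why: Iridium-catalysed aromatic C–H borylation is sterically controlled and should take the only ring C–H without an ortho neighbour, the one para to the methyl group (the future carbon 3 of ring A), after which peroxide oxidation of the C–B bond gives the phenol.

Step 3
Reactants: 4 5-hydroxy-3-methoxy-2-methylphenyl N,N-diethylcarbamate; 5 benzyl bromide
Product: 6 5-(benzyloxy)-3-methoxy-2-methylphenyl N,N-diethylcarbamate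
Conditions: BnBr, K2CO3, DMF, rt
Reagents that add atoms: benzyl bromide 5, BrCc1ccccc1
Why: Williamson etherification of the only free phenol keeps the oxygen on carbon 3 of ring A distinct from the oxygen on carbon 5 through the organolithium and hydride steps.

Step 4
Reactants: 6 5-(benzyloxy)-3-methoxy-2-methylphenyl N,N-diethylcarbamate; 7 chlorotrimethylsilane
Product: 9 3-(benzyloxy)-5-methoxy-6-methyl-2-(trimethylsilyl)phenyl N,N-diethylcarbamate, via aryllithium 8 (not isolated)
Conditions: s-BuLi, TMEDA, THF, −78 °C; then TMSCl, −78 °C to rt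
Reagents that add atoms: sec-butyllithium, [Li]C(C)CC (lithium in intermediate 8 only); chlorotrimethylsilane 7, C[Si](C)(C)Cl
Why: Directed ortho metalation should occur at carbon 4 of ring A, the only free ring position ortho to the carbamate and additionally flanked by the benzyloxy oxygen, and the aryllithium is silylated at −78 °C before an anionic Fries shift of the carbamate can set in.

Step 5
Reactants: 9 3-(benzyloxy)-5-methoxy-6-methyl-2-(trimethylsilyl)phenyl N,N-diethylcarbamate
Product: 10 3-(benzyloxy)-5-methoxy-6-methyl-2-(trimethylsilyl)phenol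
Conditions: LiAlH4, THF, reflux; aqueous work-up
Reagents that add atoms: none
Why: Hydride reduction of the aryl carbamate expels the phenoxide and carries the carbamoyl carbon off as an amine, while the benzyl ether and the aryl–silicon bond are inert to LiAlH4.

Step 6
Reactants: 10 3-(benzyloxy)-5-methoxy-6-methyl-2-(trimethylsilyl)phenol
Product: 11 3-(benzyloxy)-5-methoxy-6-methyl-2-(trimethylsilyl)phenyl acetate
Conditions: Ac2O, pyridine, DMAP (cat.), CH2Cl2, rt
Reagents that add atoms: acetic anhydride, CC(=O)OC(C)=O
Why: DMAP-catalysed O-acylation should overcome the hindrance of the phenol flanked by silicon and methyl and installs the acetate that later serves as the acyl donor.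

Step 7
Reactants: 11 3-(benzyloxy)-5-methoxy-6-methyl-2-(trimethylsilyl)phenyl acetate
Product: 12 3-hydroxy-5-methoxy-6-methyl-2-(trimethylsilyl)phenyl acetate
Conditions: H2 (1 atm), Pd/C, EtOAc, rt
Reagents that add atoms: none
Why: Neutral catalytic hydrogenolysis cleaves only the benzyl ether, leaving the aryl acetate and the aryl silane untouched, and the meta relationship of the two oxygens rules out acetyl migration.

Step 8
Reactants: 12 3-hydroxy-5-methoxy-6-methyl-2-(trimethylsilyl)phenyl acetate
Product: 13 3-acetoxy-5-methoxy-4-methyl-2-(trimethylsilyl)phenyl trifluoromethanesulfonate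
Conditions: Tf2O, pyridine, CH2Cl2, 0 °C
Reagents that add atoms: trifluoromethanesulfonic anhydride, O=S(=O)(OS(=O)(=O)C(F)(F)F)C(F)(F)F
Why: O-sulfonylation of a phenol next to silicon is the standard closing step for ortho-silylaryl triflates, and because the oxygen on carbon 5 of ring A is already acetylated no phenoxide remains that could trigger silyl migration.

Step 9
Reactants: 14 2,4,6-trihydroxytoluene
Product: 15 1-(2,4,6-trihydroxy-3-methylphenyl)ethanone
Conditions: Ac2O (1 equiv), BF3·OEt2, EtOAc, rt; aq NaOAc work-up
Reagents that add atoms: acetic anhydride, CC(=O)OC(C)=O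
Why: Friedel–Crafts C-acylation of the phloroglucinol nucleus at one of its two equivalent free positions should stop after one acetyl group because the chelated ketone deactivates the ring.

Step 10
Reactants: 15 1-(2,4,6-trihydroxy-3-methylphenyl)ethanone; 5 benzyl bromide
Product: 16 1-[4,6-bis(benzyloxy)-2-hydroxy-3-methylphenyl]ethanone
Conditions: BnBr (2 equiv), K2CO3, DMF, 0 °C to rt
Reagents that add atoms: benzyl bromide 5, BrCc1ccccc1
Why: In this Williamson etherification the unchelated hydroxyl para to the acetyl group (on carbon 2 of ring B) reacts first and, of the two chelated ortho hydroxyls, the one next to the ring hydrogen (on carbon 6) is less hindered than the one wedged between methyl and acetyl (on carbon 4), which should stay hydrogen-bonded to the ketone.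

Step 11
Reactants: 16 1-[4,6-bis(benzyloxy)-2-hydroxy-3-methylphenyl]ethanone
Product: 17 1-[4,6-bis(benzyloxy)-2-methoxy-3-methylphenyl]ethanone
Conditions: MeI, K2CO3, DMF, 50 °C
Reagents that add atoms: iodomethane, CI
Why: O-methylation (Williamson) of the remaining chelated phenol under more forcing conditions fixes the methyl ether on carbon 4 of ring B.

Step 12
Reactants: 17 1-[4,6-bis(benzyloxy)-2-methoxy-3-methylphenyl]ethanone
Product: 18 1-[2,4-bis(benzyloxy)-3-bromo-6-methoxy-5-methylphenyl]ethanone
Conditions: NBS, MeCN, 0 °C to rt, dark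
Reagents that add atoms: N-bromosuccinimide, O=C1CCC(=O)N1Br
Why: Electrophilic aromatic bromination can only take the single free position of the acetophenone ring (carbon 1 of ring B), which is ortho to both benzyloxy groups, para to the methoxy group and meta to the acetyl group.

Step 13
Reactants: 18 1-[2,4-bis(benzyloxy)-3-bromo-6-methoxy-5-methylphenyl]ethanone
Product: 20 1-[2,4-bis(benzyloxy)-3-hydroxy-6-methoxy-5-methylphenyl]ethanone, via aryl pinacol boronate 19 (not isolated)
Conditions: B2pin2, Pd2(dba)3 (cat.), XPhos, KOAc, dioxane, 100 °C; then 30% H2O2, aq NaOH, THF, 0 °C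
Reagents that add atoms: bis(pinacolato)diboron, CC1(C)OB(OC1(C)C)B1OC(C)(C)C(C)(C)O1 (boron in intermediate 19 only); hydrogen peroxide, OO
Why: Miyaura borylation with a bulky biaryl phosphine should cope with the two ortho alkoxy groups and tolerates the ketone under KOAc, and brief peroxide oxidation of the C–B bond then gives the phenol on carbon 1 of ring B, which is meta to the acetyl group and so not prone to Dakin-type cleavage.

Step 14
Reactants: 13 3-acetoxy-5-methoxy-4-methyl-2-(trimethylsilyl)phenyl trifluoromethanesulfonate; 20 1-[2,4-bis(benzyloxy)-3-hydroxy-6-methoxy-5-methylphenyl]ethanone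
Product: 23 leprolomin ring B dibenzyl ether, via 3-acetoxy-5-methoxy-4-methylbenzyne 21 (not isolated), via cesium aryl anion 22 (not isolated)
Conditions: CsF (3 equiv), 18-crown-6, THF, rt to 50 °C; 13 added slowly to 20 (1.3 equiv)
Reagents that add atoms: cesium fluoride, [Cs+].[F-] (counter-ion of intermediate 22 only)
Why: Proposed new method: fluoride attack at silicon expels triflate and forms aryne 21 between carbons 3 and 4 of ring A, the cesium phenoxide of 20 adds at carbon 3, and the carbanion 22 on carbon 4, born next to the acetate on carbon 5, attacks the ester carbonyl through a four-membered tetrahedral intermediate that collapses to the methyl ketone on carbon 4 and the phenoxide on carbon 5, protonated on work-up. The closest known reactions are fluoride-triggered O-arylation of phenols by ortho-silylaryl triflates, the anionic ortho-Fries shift of ortho-metalated aryl esters and carbamates, the thia-Fries shift that follows nucleophile addition to 3-sulfonyloxyarynes, and the acyl transfer that turns aryne–carboxylate adducts into ortho-hydroxyaryl ketones. No ring is closed and no stereocentre is formed. The step needs addition at carbon 3 and not at carbon 4, which the inductively withdrawing oxygen on carbon 5 secures by distorting the aryne towards attack at the distal carbon; carbon 3 is also flanked only by hydrogen, so the doubly ortho-substituted phenoxide can reach it. It also needs acyl transfer to outrun protonation of 22 and the acetate to survive until the aryne forms, which the 1,3-relationship of anion and ester, the aprotic THF medium, the hindered phenoxide and the slow addition of 13 are meant to ensure.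

Step 15
Reactants: 23 leprolomin ring B dibenzyl ether
Product: 24 leprolomin
Conditions: H2 (1 atm), Pd/C, EtOAc, rt
Reagents that add atoms: none
Why: Catalytic hydrogenolysis under neutral conditions should cleave both benzyl ethers while the diaryl ether, the methyl ethers and the two chelated aryl ketones stay intact.

Compound list
1 | 3-methoxy-2-methylphenol | COc1cccc(O)c1C | starting material
2 | 3-methoxy-2-methylphenyl N,N-diethylcarbamate | CCN(CC)C(=O)Oc1cccc(OC)c1C | intermediate
3 | 3-methoxy-2-methyl-5-(4,4,5,5-tetramethyl-1,3,2-dioxaborolan-2-yl)phenyl N,N-diethylcarbamate | CCN(CC)C(=O)Oc1cc(B2OC(C)(C)C(C)(C)O2)cc(OC)c1C | intermediate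
4 | 5-hydroxy-3-methoxy-2-methylphenyl N,N-diethylcarbamate | CCN(CC)C(=O)Oc1cc(O)cc(OC)c1C | intermediate
5 | benzyl bromide | BrCc1ccccc1 | starting material
6 | 5-(benzyloxy)-3-methoxy-2-methylphenyl N,N-diethylcarbamate | CCN(CC)C(=O)Oc1cc(OCc2ccccc2)cc(OC)c1C | intermediate
7 | chlorotrimethylsilane | C[Si](C)(C)Cl | starting material
8 | [6-(benzyloxy)-2-(diethylcarbamoyloxy)-4-methoxy-3-methylphenyl]lithium | [Li]c1c(OC(=O)N(CC)CC)c(C)c(OC)cc1OCc1ccccc1 | intermediate
9 | 3-(benzyloxy)-5-methoxy-6-methyl-2-(trimethylsilyl)phenyl N,N-diethylcarbamate | CCN(CC)C(=O)Oc1c([Si](C)(C)C)c(OCc2ccccc2)cc(OC)c1C | intermediate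
10 | 3-(benzyloxy)-5-methoxy-6-methyl-2-(trimethylsilyl)phenol | Cc1c(O)c([Si](C)(C)C)c(OCc2ccccc2)cc1OC | intermediate
11 | 3-(benzyloxy)-5-methoxy-6-methyl-2-(trimethylsilyl)phenyl acetate | CC(=O)Oc1c([Si](C)(C)C)c(OCc2ccccc2)cc(OC)c1C | intermediate
12 | 3-hydroxy-5-methoxy-6-methyl-2-(trimethylsilyl)phenyl acetate | CC(=O)Oc1c([Si](C)(C)C)c(O)cc(OC)c1C | intermediate
13 | 3-acetoxy-5-methoxy-4-methyl-2-(trimethylsilyl)phenyl trifluoromethanesulfonate | COc1cc(OS(=O)(=O)C(F)(F)F)c([Si](C)(C)C)c(OC(C)=O)c1C | intermediate
14 | 2,4,6-trihydroxytoluene | Cc1c(O)cc(O)cc1O | starting material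
15 | 1-(2,4,6-trihydroxy-3-methylphenyl)ethanone | CC(=O)c1c(O)cc(O)c(C)c1O | intermediate
16 | 1-[4,6-bis(benzyloxy)-2-hydroxy-3-methylphenyl]ethanone | CC(=O)c1c(O)c(C)c(OCc2ccccc2)cc1OCc1ccccc1 | intermediate
17 | 1-[4,6-bis(benzyloxy)-2-methoxy-3-methylphenyl]ethanone | CC(=O)c1c(OC)c(C)c(OCc2ccccc2)cc1OCc1ccccc1 | intermediate
18 | 1-[2,4-bis(benzyloxy)-3-bromo-6-methoxy-5-methylphenyl]ethanone | CC(=O)c1c(OC)c(C)c(OCc2ccccc2)c(Br)c1OCc1ccccc1 | intermediate
19 | 1-[2,4-bis(benzyloxy)-6-methoxy-5-methyl-3-(4,4,5,5-tetramethyl-1,3,2-dioxaborolan-2-yl)phenyl]ethanone | CC(=O)c1c(OC)c(C)c(OCc2ccccc2)c(B2OC(C)(C)C(C)(C)O2)c1OCc1ccccc1 | intermediate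
20 | 1-[2,4-bis(benzyloxy)-3-hydroxy-6-methoxy-5-methylphenyl]ethanone | CC(=O)c1c(OC)c(C)c(OCc2ccccc2)c(O)c1OCc1ccccc1 | intermediate
21 | 3-acetoxy-5-methoxy-4-methylbenzyne (triple bond between carbons 3 and 4 of ring A) | COC1=CC#CC(OC(C)=O)=C1C | intermediate
22 | cesium salt of the aryl anion on carbon 4 of ring A, formed by addition of the phenoxide of 20 to carbon 3 of 21 | COc1cc(Oc2c(OCc3ccccc3)c(C)c(OC)c(C(C)=O)c2OCc2ccccc2)[c-]c(OC(C)=O)c1C.[Cs+] | intermediate
23 | leprolomin ring B dibenzyl ether, 1-[3-(2-acetyl-3-hydroxy-5-methoxy-4-methylphenoxy)-2,4-bis(benzyloxy)-6-methoxy-5-methylphenyl]ethanone | COc1cc(Oc2c(OCc3ccccc3)c(C)c(OC)c(C(C)=O)c2OCc2ccccc2)c(C(C)=O)c(O)c1C | intermediate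
24 | leprolomin | COc1cc(Oc2c(O)c(C)c(OC)c(C(C)=O)c2O)c(C(C)=O)c(O)c1C | target

Total step count: 15. Longest linear sequence: 10 steps (steps 1 to 8, then 14 and 15); the ring B branch is steps 9 to 13.

Steps most likely to fail

Step 14 (Proposed new method). The aryl anion may be protonated before it reaches the ester, or the acetate may be transferred to phenoxide or fluoride before the aryne forms. The fallback uses known chemistry, sets out from 15 and 20 and comes back to the route at 23. Methylation of the unchelated hydroxyl para to the acetyl group of 15 (MeI, 1 equiv, K2CO3, acetone) should give 1-(2,6-dihydroxy-4-methoxy-3-methylphenyl)ethanone F1. Sulfonylation of its less hindered chelated hydroxyl, the one next to the ring hydrogen (PhNTf2, Et3N, CH2Cl2), should give 2-acetyl-3-hydroxy-5-methoxy-4-methylphenyl trifluoromethanesulfonate F2. A Buchwald–Hartwig diaryl ether coupling of F2, whose triflate is activated by the ortho acetyl group, with phenol 20 (Pd(OAc)2, 2-di-tert-butylphosphino-2′,4′,6′-triisopropylbiphenyl, K3PO4, toluene, 100 °C) should then give 23 with the ketone already in place.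

Step 10. Discrimination between the two chelated hydroxyls may be poor, and C-benzylation at the free ring carbon may compete. The fallback sets out from 4 and comes back at 17. LiAlH4 cleavage of the carbamate of 4 should give 5-methoxy-4-methylbenzene-1,3-diol F3. Friedel–Crafts acetylation (Ac2O, BF3·OEt2) should go para to one hydroxyl and ortho to the other, between the methoxy and a hydroxyl group and not between the two hydroxyls, giving 1-(4,6-dihydroxy-2-methoxy-3-methylphenyl)ethanone F4. Here the methyl ether is fixed before the ketone arrives, so exhaustive benzylation of both hydroxyls (BnBr, K2CO3, DMF, 60 °C) gives 17 with no choice between oxygens.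

Step 13. Oxidative addition at the doubly ortho-alkoxylated bromide may be slow, leading to protodebromination instead of borylation. The fallback sets out from 17 and comes back at 20. Vilsmeier–Haack formylation of the free ring position (POCl3, DMF) should give 3-acetyl-2,6-bis(benzyloxy)-4-methoxy-5-methylbenzaldehyde F5. Baeyer–Villiger oxidation with mCPBA in CH2Cl2, in which the aldehyde reacts far faster than the hindered methyl ketone, should give 3-acetyl-2,6-bis(benzyloxy)-4-methoxy-5-methylphenyl formate F6. Methanolysis (K2CO3, MeOH) then gives 20.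

Further compounds
F1 | step 14 | 1-(2,6-dihydroxy-4-methoxy-3-methylphenyl)ethanone | CC(=O)c1c(O)cc(OC)c(C)c1O
F2 | step 14 | 2-acetyl-3-hydroxy-5-methoxy-4-methylphenyl trifluoromethanesulfonate | CC(=O)c1c(O)c(C)c(OC)cc1OS(=O)(=O)C(F)(F)F
F3 | step 10 | 5-methoxy-4-methylbenzene-1,3-diol | COc1cc(O)cc(O)c1C
F4 | step 10 | 1-(4,6-dihydroxy-2-methoxy-3-methylphenyl)ethanone | CC(=O)c1c(OC)c(C)c(O)cc1O
F5 | step 13 | 3-acetyl-2,6-bis(benzyloxy)-4-methoxy-5-methylbenzaldehyde | CC(=O)c1c(OC)c(C)c(OCc2ccccc2)c(C=O)c1OCc1ccccc1
F6 | step 13 | 3-acetyl-2,6-bis(benzyloxy)-4-methoxy-5-methylphenyl formate | CC(=O)c1c(OC)c(C)c(OCc2ccccc2)c(OC=O)c1OCc1ccccc1
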